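**Plan**

1. Numbering (cembrane): C1 carries the isopropyl group, C4 the methyl, C6 the lactone oxygen, C8 the lactone carbonyl C19, C12 the CO2Me (C20), C13 the OH, C14 the ring CH2.
2. Cuts, in retrosynthetic order: C12–C20 (CO2Me from an alkenyl iodide), C7=C8 (butenolide by metathesis across the macrocycle), C13–C14 (allylboration), O–C19 (ester), C2–C3 (boron 1,2-shift).
3. Enabling feature: HO–C13–C14H2–C1(iPr)=C2H in the 14-membered ring is a homoallylic alcohol and C2 is allylic to both C1 and C3, so boron on C2 of a C1=C14/C3=C4 diene delivers C14 to a C13 aldehyde and leaves the C1=C2–C3=C4 diene.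
4. Forward: boronate alcohol 16 and acid 25 are joined as an ester; oxidation to the iodoenal triggers closure of the 15-membered lactone ring (key step); metathesis across that ring makes the butenolide and with it the 14-membered carbocycle; carbonylation at C12 finishes.
5. Stereochemistry: C6 from (S)-2-vinyloxirane; C2–B from a diol-directed Matteson homologation and an invertive 1,2-shift; C13 and the C1=C2 geometry by 1,3-chirality transfer from C2; C3=C4 by syn-carboalumination; C11=C12 by trans-hydrostannation.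
6. Helpers: iodine on C12 (placeholder for CO2Me, exchanged in step 16), the boronic ester (shed in the key step), the CH2 termini on C7 and C8 (lost as ethene in step 15).

Key step: step 14

Assumption: an (R,R)-diol boronic ester is taken to give the (αS)-chloride in the Matteson homologation (step 2); were the sense opposite, the (S,S)-diol would be used and nothing else changes. Compounds 1, 2, 8 and 17 are taken as commercial.

**Route**

Step 1
Reactants: 1 2-bromo-3-methylbut-1-ene; 2 (1R,2R)-1,2-dicyclohexylethane-1,2-diol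
Product: 5 (4R,5R)-4,5-dicyclohexyl-2-(3-methylbut-1-en-2-yl)-1,3,2-dioxaborolane, via Grignard reagent 3 (not isolated), via boronic acid 4 (not isolated)
Conditions: Mg, THF, 40 °C; B(OMe)3, −78 °C; aq HCl; then 2, MgSO4, Et2O, 23 °C
Reagents that add atoms: trimethyl borate, COB(OC)OC
Why: Grignard formation, borylation and esterification of the boronic acid with the C2-symmetric diol is the standard entry to an alkenylboronic ester carrying a chiral director; no stereocentre is formed.

Step 2
Reactants: 5 (4R,5R)-4,5-dicyclohexyl-2-(3-methylbut-1-en-2-yl)-1,3,2-dioxaborolane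
Product: 7 (4R,5R)-2-[(1S)-1-chloro-3-methyl-2-methylidenebutyl]-4,5-dicyclohexyl-1,3,2-dioxaborolane, via borate complex 6 (not isolated)
Conditions: CH2Cl2, n-BuLi, THF, −100 °C; 5; ZnCl2, −100 → 23 °C
Reagents that add atoms: dichloromethane (as LiCHCl2), ClCCl
Why: Matteson homologation: LiCHCl2 adds to boron and the ZnCl2-assisted 1,2-shift of the alkenyl group expels one of the two diastereotopic chlorides, the (R,R)-diol directing the shift so that the (S)-chloride should result.

Step 3
Reactants: 8 (2S)-2-ethenyloxirane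
Product: 9 (3R)-hex-1-en-5-yn-3-ol
Conditions: LiC≡CH·H2NCH2CH2NH2, DMSO, 15 → 23 °C; H2O
Reagents that add atoms: lithium acetylide–ethylenediamine complex, [Li]C#C.NCCN
Why: SN2 opening of the epoxide at its unhindered CH2 terminus by the hard acetylide leaves the existing stereocentre untouched, so the (S)-epoxide should give the (3R)-alcohol (only the descriptor changes).

Step 4
Reactants: 9 (3R)-hex-1-en-5-yn-3-ol
Product: 11 (3R,5E)-6-iodo-5-methylhexa-1,5-dien-3-ol, via alkenylalane 10 (not isolated)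
Conditions: AlMe3, Cp2ZrCl2, CH2Cl2, 0 → 23 °C; I2, THF, −30 °C; aq HCl work-up
Reagents that add atoms: trimethylaluminium, C[Al](C)C; iodine, I-I
Why: Negishi carboalumination adds methyl and aluminium syn across the terminal alkyne with aluminium at the terminus (the hydroxyl is carried as its aluminium alkoxide), and iodinolysis with retention should give the (E)-iodide that fixes the C3=C4 geometry.

Step 5
Reactants: 11 (3R,5E)-6-iodo-5-methylhexa-1,5-dien-3-ol
Product: 12 triethyl{[(3R,5E)-6-iodo-5-methylhexa-1,5-dien-3-yl]oxy}silane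
Conditions: Et3SiCl, imidazole, CH2Cl2, 0 °C
Reagents that add atoms: chlorotriethylsilane, CC[Si](Cl)(CC)CC
Why: Silylation masks the hydroxyl, whose alkoxide would otherwise displace chloride from 7 in step 6.

Step 6
Reactants: 12 triethyl{[(3R,5E)-6-iodo-5-methylhexa-1,5-dien-3-yl]oxy}silane; 7 (4R,5R)-2-[(1S)-1-chloro-3-methyl-2-methylidenebutyl]-4,5-dicyclohexyl-1,3,2-dioxaborolane
Product: 16 (3R,5E,7S)-7-[(4R,5R)-4,5-dicyclohexyl-1,3,2-dioxaborolan-2-yl]-5,9-dimethyl-8-methylidenedeca-1,5-dien-3-ol, via alkenyllithium 13 (not isolated), via borate complex 14 (not isolated), via silyl ether 15 (not isolated)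
Conditions: t-BuLi, Et2O, −78 °C; 7; ZnCl2, −78 → 23 °C; then MeOH, PPTS, 23 °C
Reagents that add atoms: none
Why: Iodine–lithium exchange with retention gives 13, which adds to the boron of 7, and the stereospecific 1,2-shift of the alkenyl group with inversion at the chloride-bearing carbon (Matteson substitution of an α-chloro boronic ester) should turn the (S)-chloride into the (S)-configured doubly allylic boronic ester, after which acidic methanol removes the silyl group.

Step 7
Reactants: 17 hexa-1,5-diyne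
Product: 19 hepta-2,6-diyn-1-ol, via lithium acetylide 18 (not isolated)
Conditions: 17 in excess, n-BuLi, THF, −78 °C; (CH2O)n, −78 → 23 °C; H2O
Reagents that add atoms: paraformaldehyde (as formaldehyde), C=O
Why: Monodeprotonation of the diyne and addition of the acetylide to formaldehyde is the standard hydroxymethylation of a terminal alkyne.

Step 8
Reactants: 19 hepta-2,6-diyn-1-ol
Product: 20 methyl 7-hydroxy-2-methylidenehept-5-ynoate
Conditions: Pd(OAc)2, 2-(diphenylphosphino)pyridine, MeSO3H, CO (30 bar), MeOH, 50 °C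
Reagents that add atoms: carbon monoxide, [C-]#[O+]; methanol, CO
Why: Palladium-catalysed Markovnikov methoxycarbonylation of a terminal alkyne with a 2-pyridylphosphine ligand and acid gives the 2-substituted acrylate, the internal alkyne reacting far more slowly.

Step 9
Reactants: 20 methyl 7-hydroxy-2-methylidenehept-5-ynoate
Product: 22 methyl (5Z)-7-hydroxy-6-iodo-2-methylidenehept-5-enoate, via alkenylstannane 21 (not isolated)
Conditions: Bu3SnH, [Cp*RuCl]4, CH2Cl2, 23 °C; then I2, 0 °C
Reagents that add atoms: iodine, I-I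
Why: Hydroxyl-directed ruthenium-catalysed trans-hydrostannation places tin on the alkyne carbon next to the carbinol and hydrogen trans to it, and iododestannylation with retention should give the (Z)-2-iodoallylic alcohol with iodine cis to the chain, the geometry later needed at C11=C12.

Step 10
Reactants: 22 methyl (5Z)-7-hydroxy-6-iodo-2-methylidenehept-5-enoate
Product: 23 (5Z)-7-hydroxy-6-iodo-2-methylidenehept-5-enoic acid
Conditions: LiOH, THF–H2O, 0 → 23 °C; aq HCl to pH 3
Reagents that add atoms: lithium hydroxide, [Li+].[OH-]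
Why: Saponification of the methyl ester; the iodoalkene and the acrylate are stable to cold aqueous hydroxide.

Step 11
Reactants: 23 (5Z)-7-hydroxy-6-iodo-2-methylidenehept-5-enoic acid
Product: 25 (5Z)-6-iodo-2-methylidene-7-(triethylsilyloxy)hept-5-enoic acid, via silyl ester 24 (not isolated)
Conditions: Et3SiCl, imidazole, CH2Cl2, 0 °C; then H2O–THF, 23 °C
Reagents that add atoms: chlorotriethylsilane, CC[Si](Cl)(CC)CC
Why: Hydroxyl and carboxyl are both silylated and the labile silyl ester is then hydrolysed selectively, leaving the primary silyl ether.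

Step 12
Reactants: 16 (3R,5E,7S)-7-[(4R,5R)-4,5-dicyclohexyl-1,3,2-dioxaborolan-2-yl]-5,9-dimethyl-8-methylidenedeca-1,5-dien-3-ol; 25 (5Z)-6-iodo-2-methylidene-7-(triethylsilyloxy)hept-5-enoic acid
Product: 26 (3R,5E,7S)-7-[(4R,5R)-4,5-dicyclohexyl-1,3,2-dioxaborolan-2-yl]-5,9-dimethyl-8-methylidenedeca-1,5-dien-3-yl (5Z)-6-iodo-2-methylidene-7-(triethylsilyloxy)hept-5-enoate
Conditions: DCC, DMAP, CH2Cl2, 0 → 23 °C
Reagents that add atoms: none
Why: Steglich esterification joins the two fragments under neutral conditions that the allylic boronic ester tolerates; C6 is not touched.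

Step 13
Reactants: 26 the silyl ether ester of step 12
Product: 27 (3R,5E,7S)-7-[(4R,5R)-4,5-dicyclohexyl-1,3,2-dioxaborolan-2-yl]-5,9-dimethyl-8-methylidenedeca-1,5-dien-3-yl (5Z)-7-hydroxy-6-iodo-2-methylidenehept-5-enoate
Conditions: PPTS, MeOH–CH2Cl2, 0 °C
Reagents that add atoms: none
Why: Mild acid methanolysis cleaves the primary triethylsilyl ether and leaves the boronic ester and the ester linkage.

Step 14
Reactants: 27 the hydroxy ester of step 13
Product: 30 (6Z,8S,10E,12E,15R)-15-ethenyl-8-hydroxy-7-iodo-13-methyl-3-methylidene-10-(propan-2-yl)-1-oxacyclopentadeca-6,10,12-trien-2-one, via iodoenal 28 (not isolated), via borate ester 29 (not isolated)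
Conditions: Dess–Martin periodinane, CH2Cl2 (0.02 M), 0 °C; dilute with PhMe to 1 mM, 45 °C; H2O work-up
Reagents that add atoms: none
Why: Proposed new method: Dess–Martin oxidation unveils the (Z)-2-iodoenal 28, whose carbonyl oxygen binds the boron on C2 so that C14, the terminus of the isopropyl-bearing allyl arm, is delivered to C13 through a closed six-membered chair (an allylboration); the closest known reactions are bimolecular and small-ring intramolecular allylborations of α-substituted allylboronic esters, which proceed with 1,3-chirality transfer, whereas a closure of this ring size is untested. The ring that closes is the 15-membered lactone perimeter C13–C14–C1–C2–C3–C4–C5–C6–O–C19–C8–C9–C10–C11–C12, by attack of C14 on the aldehyde carbon while the C2–B bond is given up and the C1=C14 double bond moves to C1=C2. C13 is controlled by the boron-bearing centre C2: with the aldehyde substituent equatorial and the C3 alkenyl group axial (the equatorial placement suffers A(1,2) strain against the isopropyl group on C1), the (2S)-boronate should give (13S) and a C1=C2 bond with C3 cis to C14, which is the (1E) diene of the target. The step needs C14 to react in preference to C4 and ring closure to outrun dimerisation; the first is secured because attack through C4 would build a quaternary centre in an 11-membered ring, the second by high dilution. No base, metal or Lewis acid is present, so the acrylate, the iodoalkene and C6 are not at risk.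

Step 15
Reactants: 30 the 15-membered lactone of step 14
Product: 31 (1E,3E,6R,7Z,11Z,13S)-13-hydroxy-12-iodo-20-norcembra-1,3,7,11-tetraen-19,6-olide
Conditions: second-generation Grubbs catalyst, PhMe (2 mM), 80 °C
Reagents that add atoms: none
Why: Ring-closing metathesis between the C6 vinyl group and the C8 methylidene across the lactone, a five-membered closure well known for butenolides from acrylate esters of allylic alcohols, should give the butenolide and thereby the 14-membered carbocycle with loss of ethene; the trisubstituted ring alkenes and the iodoalkene are poor metathesis partners.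

Step 16
Reactants: 31 the iodo butenolide of step 15
Product: 32 methyl (1E,3E,6R,7Z,11Z,13S)-13-hydroxycembra-1,3,7,11-tetraen-19,6-olid-20-oate (CNP0173999.1)
Conditions: PdCl2(PPh3)2, CO (1 atm), Et3N, MeOH–THF, 45 °C
Reagents that add atoms: carbon monoxide, [C-]#[O+]; methanol, CO
Why: Palladium-catalysed methoxycarbonylation (oxidative addition to zerovalent palladium, CO insertion, methanolysis) replaces iodine by CO2Me with retention of the C11=C12 geometry, and the weak amine base should leave C6 and C13 untouched.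

**Compound list**

1 | 2-bromo-3-methylbut-1-ene | C=C(Br)C(C)C | starting material
2 | (1R,2R)-1,2-dicyclohexylethane-1,2-diol | O[C@H](C1CCCCC1)[C@H](O)C1CCCCC1 | starting material
3 | (3-methylbut-1-en-2-yl)magnesium bromide | C=C([Mg]Br)C(C)C | intermediate
4 | (3-methylbut-1-en-2-yl)boronic acid | C=C(B(O)O)C(C)C | intermediate
5 | (4R,5R)-4,5-dicyclohexyl-2-(3-methylbut-1-en-2-yl)-1,3,2-dioxaborolane | C=C(C(C)C)B1O[C@H](C2CCCCC2)[C@@H](C2CCCCC2)O1 | intermediate
6 | lithium (4R,5R)-4,5-dicyclohexyl-2-(dichloromethyl)-2-(3-methylbut-1-en-2-yl)-1,3,2-dioxaborolan-2-uide | [Li+].ClC(Cl)[B-]1(C(=C)C(C)C)O[C@H](C2CCCCC2)[C@@H](C2CCCCC2)O1 | intermediate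
7 | (4R,5R)-2-[(1S)-1-chloro-3-methyl-2-methylidenebutyl]-4,5-dicyclohexyl-1,3,2-dioxaborolane | C=C(C(C)C)[C@@H](Cl)B1O[C@H](C2CCCCC2)[C@@H](C2CCCCC2)O1 | intermediate
8 | (2S)-2-ethenyloxirane | C=C[C@H]1CO1 | starting material
9 | (3R)-hex-1-en-5-yn-3-ol | C=C[C@H](O)CC#C | intermediate
10 | dimethyl[(1E,4R)-4-(dimethylalumanyloxy)-2-methylhexa-1,5-dien-1-yl]alane | C=C[C@H](O[Al](C)C)C/C(C)=C/[Al](C)C | intermediate
11 | (3R,5E)-6-iodo-5-methylhexa-1,5-dien-3-ol | C=C[C@H](O)C/C(C)=C/I | intermediate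
12 | triethyl{[(3R,5E)-6-iodo-5-methylhexa-1,5-dien-3-yl]oxy}silane | C=C[C@H](O[Si](CC)(CC)CC)C/C(C)=C/I | intermediate
13 | [(1E,4R)-2-methyl-4-(triethylsilyloxy)hexa-1,5-dien-1-yl]lithium | C=C[C@H](O[Si](CC)(CC)CC)C/C(C)=C/[Li] | intermediate
14 | lithium borate complex of 13 and 7 (boron bears the alkenyl group of 13, the (1S)-1-chloro-3-methyl-2-methylidenebutyl group and the diol) | [Li+].C=C[C@H](O[Si](CC)(CC)CC)C/C(C)=C/[B-]1([C@H](Cl)C(=C)C(C)C)O[C@H](C2CCCCC2)[C@@H](C2CCCCC2)O1 | intermediate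
15 | triethylsilyl ether of 16 | C=C[C@H](O[Si](CC)(CC)CC)C/C(C)=C/[C@@H](C(=C)C(C)C)B1O[C@H](C2CCCCC2)[C@@H](C2CCCCC2)O1 | intermediate
16 | (3R,5E,7S)-7-[(4R,5R)-4,5-dicyclohexyl-1,3,2-dioxaborolan-2-yl]-5,9-dimethyl-8-methylidenedeca-1,5-dien-3-ol | C=C[C@H](O)C/C(C)=C/[C@@H](C(=C)C(C)C)B1O[C@H](C2CCCCC2)[C@@H](C2CCCCC2)O1 | intermediate
17 | hexa-1,5-diyne | C#CCCC#C | starting material
18 | lithium hexa-1,5-diyn-1-ide | [Li]C#CCCC#C | intermediate
19 | hepta-2,6-diyn-1-ol | OCC#CCCC#C | intermediate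
20 | methyl 7-hydroxy-2-methylidenehept-5-ynoate | COC(=O)C(=C)CCC#CCO | intermediate
21 | methyl (5Z)-7-hydroxy-2-methylidene-6-(tributylstannyl)hept-5-enoate | COC(=O)C(=C)CC/C=C(\[Sn](CCCC)(CCCC)CCCC)CO | intermediate
22 | methyl (5Z)-7-hydroxy-6-iodo-2-methylidenehept-5-enoate | COC(=O)C(=C)CC/C=C(\I)CO | intermediate
23 | (5Z)-7-hydroxy-6-iodo-2-methylidenehept-5-enoic acid | OC(=O)C(=C)CC/C=C(\I)CO | intermediate
24 | triethylsilyl (5Z)-6-iodo-2-methylidene-7-(triethylsilyloxy)hept-5-enoate | CC[Si](CC)(CC)OC(=O)C(=C)CC/C=C(\I)CO[Si](CC)(CC)CC | intermediate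
25 | (5Z)-6-iodo-2-methylidene-7-(triethylsilyloxy)hept-5-enoic acid | OC(=O)C(=C)CC/C=C(\I)CO[Si](CC)(CC)CC | intermediate
26 | (3R,5E,7S)-7-[(4R,5R)-4,5-dicyclohexyl-1,3,2-dioxaborolan-2-yl]-5,9-dimethyl-8-methylidenedeca-1,5-dien-3-yl (5Z)-6-iodo-2-methylidene-7-(triethylsilyloxy)hept-5-enoate | C=C[C@H](OC(=O)C(=C)CC/C=C(\I)CO[Si](CC)(CC)CC)C/C(C)=C/[C@@H](C(=C)C(C)C)B1O[C@H](C2CCCCC2)[C@@H](C2CCCCC2)O1 | intermediate
27 | (3R,5E,7S)-7-[(4R,5R)-4,5-dicyclohexyl-1,3,2-dioxaborolan-2-yl]-5,9-dimethyl-8-methylidenedeca-1,5-dien-3-yl (5Z)-7-hydroxy-6-iodo-2-methylidenehept-5-enoate | C=C[C@H](OC(=O)C(=C)CC/C=C(\I)CO)C/C(C)=C/[C@@H](C(=C)C(C)C)B1O[C@H](C2CCCCC2)[C@@H](C2CCCCC2)O1 | intermediate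
28 | (3R,5E,7S)-7-[(4R,5R)-4,5-dicyclohexyl-1,3,2-dioxaborolan-2-yl]-5,9-dimethyl-8-methylidenedeca-1,5-dien-3-yl (5Z)-6-iodo-2-methylidene-7-oxohept-5-enoate | C=C[C@H](OC(=O)C(=C)CC/C=C(\I)C=O)C/C(C)=C/[C@@H](C(=C)C(C)C)B1O[C@H](C2CCCCC2)[C@@H](C2CCCCC2)O1 | intermediate
29 | borate ester of 30 (the C13 oxygen carries the (4R,5R)-4,5-dicyclohexyl-1,3,2-dioxaborolan-2-yl group) | I/C1=C\CCC(=C)C(=O)O[C@@H](C=C)C/C(C)=C/C=C(/C(C)C)C[C@@H]1OB1O[C@H](C2CCCCC2)[C@@H](C2CCCCC2)O1 | intermediate
30 | (6Z,8S,10E,12E,15R)-15-ethenyl-8-hydroxy-7-iodo-13-methyl-3-methylidene-10-(propan-2-yl)-1-oxacyclopentadeca-6,10,12-trien-2-one | I/C1=C\CCC(=C)C(=O)O[C@@H](C=C)C/C(C)=C/C=C(/C(C)C)C[C@@H]1O | intermediate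
31 | (1E,3E,6R,7Z,11Z,13S)-13-hydroxy-12-iodo-20-norcembra-1,3,7,11-tetraen-19,6-olide | I/C1=C\CCC2=C[C@@H](C/C(C)=C/C=C(/C(C)C)C[C@@H]1O)OC2=O | intermediate
32 | methyl (1E,3E,6R,7Z,11Z,13S)-13-hydroxycembra-1,3,7,11-tetraen-19,6-olid-20-oate (CNP0173999.1) | COC(=O)/C1=C\CCC2=C[C@@H](C/C(C)=C/C=C(/C(C)C)C[C@@H]1O)OC2=O | target

**Count and risks**

Total step count: 16. Longest linear sequence: 10 steps (steps 7 to 11, then 12 to 16).

Steps most likely to fail:

1. Step 14 (proposed ring closure). The closed transition state may be reached too slowly at high dilution, so that bimolecular allylboration and oligomerisation take over, or ring strain may favour the chair with C3 equatorial and give the wrong C13/C1=C2 pairing. Fallback, setting out from 16 and 22 and coming back at 30: 22 would be oxidised with MnO2 to methyl (5Z)-6-iodo-2-methylidene-7-oxohept-5-enoate F1. F1 would be combined with 16 at high concentration (CH2Cl2, 23 °C; H2O work-up), a bimolecular allylboration of an α-substituted allylboronic ester of the established kind, which should give methyl (5Z,7S,9E,11E,14R)-7,14-dihydroxy-6-iodo-12-methyl-2-methylidene-9-(propan-2-yl)hexadeca-5,9,11,15-tetraenoate F2 by the same chair. Saponification (LiOH) would give (5Z,7S,9E,11E,14R)-7,14-dihydroxy-6-iodo-12-methyl-2-methylidene-9-(propan-2-yl)hexadeca-5,9,11,15-tetraenoic acid F3. Yamaguchi macrolactonisation (2,4,6-trichlorobenzoyl chloride, Et3N; DMAP, PhMe, high dilution) at the C6 hydroxyl, the C13 hydroxyl being able to close only an eight-membered ring, would then form the ring at the ester bond and return the route to 30.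

2. Step 6 (boron 1,2-shift). Migration in the hindered borate may be slow, and chloride exchange or allylic transposition may erode the configuration at C2. Fallback, setting out from 12 and coming back at 30, in which the order of the two alkenyl groups is reversed: 13, made from 12 as before, would be borylated with B(OMe)3 and esterified with (1S,2S)-1,2-dicyclohexylethane-1,2-diol to give (4S,5S)-4,5-dicyclohexyl-2-[(1E,4R)-2-methyl-4-(triethylsilyloxy)hexa-1,5-dien-1-yl]-1,3,2-dioxaborolane F4. Matteson homologation (LiCHCl2, ZnCl2) would give (4S,5S)-2-[(1R,2E,5R)-1-chloro-3-methyl-5-(triethylsilyloxy)hepta-2,6-dien-1-yl]-4,5-dicyclohexyl-1,3,2-dioxaborolane F5. The small Grignard reagent 3, used in excess, followed by PPTS in MeOH, would give (3R,5E,7S)-7-[(4S,5S)-4,5-dicyclohexyl-1,3,2-dioxaborolan-2-yl]-5,9-dimethyl-8-methylidenedeca-1,5-dien-3-ol F6, which has the same (S) centre at C2 and differs from 16 only in the diol. Esterification with 25 as in step 12 would give (3R,5E,7S)-7-[(4S,5S)-4,5-dicyclohexyl-1,3,2-dioxaborolan-2-yl]-5,9-dimethyl-8-methylidenedeca-1,5-dien-3-yl (5Z)-6-iodo-2-methylidene-7-(triethylsilyloxy)hept-5-enoate F7, and desilylation as in step 13 would give (3R,5E,7S)-7-[(4S,5S)-4,5-dicyclohexyl-1,3,2-dioxaborolan-2-yl]-5,9-dimethyl-8-methylidenedeca-1,5-dien-3-yl (5Z)-7-hydroxy-6-iodo-2-methylidenehept-5-enoate F8. Under the conditions of step 14 the diol is shed and the route is rejoined at 30.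

3. Step 15 (metathesis across the macrocycle). The lactone may not reach the s-cis ester conformation needed to bring the two alkenes together, so that ring-opening oligomerisation competes. Fallback, setting out from 26 and coming back at 31, in which the butenolide is closed before the macrocycle: 26 would be treated with the second-generation Grubbs catalyst (PhMe, 60 °C) to give (5R)-5-{(2E,4S)-4-[(4R,5R)-4,5-dicyclohexyl-1,3,2-dioxaborolan-2-yl]-2,6-dimethyl-5-methylidenehept-2-en-1-yl}-3-[(3Z)-4-iodo-5-(triethylsilyloxy)pent-3-en-1-yl]furan-2(5H)-one F9. PPTS in MeOH would give (5R)-5-{(2E,4S)-4-[(4R,5R)-4,5-dicyclohexyl-1,3,2-dioxaborolan-2-yl]-2,6-dimethyl-5-methylidenehept-2-en-1-yl}-3-[(3Z)-5-hydroxy-4-iodopent-3-en-1-yl]furan-2(5H)-one F10. Oxidation and ring closure under the conditions of step 14 would then form the 14-membered carbocycle directly, with the butenolide as a turn element, and give 31.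

Further compounds
F1 | step 14 | methyl (5Z)-6-iodo-2-methylidene-7-oxohept-5-enoate | COC(=O)C(=C)CC/C=C(\I)C=O
F2 | step 14 | methyl (5Z,7S,9E,11E,14R)-7,14-dihydroxy-6-iodo-12-methyl-2-methylidene-9-(propan-2-yl)hexadeca-5,9,11,15-tetraenoate | COC(=O)C(=C)CC/C=C(\I)[C@@H](O)C/C(C(C)C)=C\C=C(/C)C[C@@H](O)C=C
F3 | step 14 | (5Z,7S,9E,11E,14R)-7,14-dihydroxy-6-iodo-12-methyl-2-methylidene-9-(propan-2-yl)hexadeca-5,9,11,15-tetraenoic acid | OC(=O)C(=C)CC/C=C(\I)[C@@H](O)C/C(C(C)C)=C\C=C(/C)C[C@@H](O)C=C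
F4 | step 6 | (4S,5S)-4,5-dicyclohexyl-2-[(1E,4R)-2-methyl-4-(triethylsilyloxy)hexa-1,5-dien-1-yl]-1,3,2-dioxaborolane | C=C[C@H](O[Si](CC)(CC)CC)C/C(C)=C/B1O[C@@H](C2CCCCC2)[C@H](C2CCCCC2)O1
F5 | step 6 | (4S,5S)-2-[(1R,2E,5R)-1-chloro-3-methyl-5-(triethylsilyloxy)hepta-2,6-dien-1-yl]-4,5-dicyclohexyl-1,3,2-dioxaborolane | C=C[C@H](O[Si](CC)(CC)CC)C/C(C)=C/[C@H](Cl)B1O[C@@H](C2CCCCC2)[C@H](C2CCCCC2)O1
F6 | step 6 | (3R,5E,7S)-7-[(4S,5S)-4,5-dicyclohexyl-1,3,2-dioxaborolan-2-yl]-5,9-dimethyl-8-methylidenedeca-1,5-dien-3-ol | C=C[C@H](O)C/C(C)=C/[C@@H](C(=C)C(C)C)B1O[C@@H](C2CCCCC2)[C@H](C2CCCCC2)O1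
F7 | step 6 | (3R,5E,7S)-7-[(4S,5S)-4,5-dicyclohexyl-1,3,2-dioxaborolan-2-yl]-5,9-dimethyl-8-methylidenedeca-1,5-dien-3-yl (5Z)-6-iodo-2-methylidene-7-(triethylsilyloxy)hept-5-enoate | C=C[C@H](OC(=O)C(=C)CC/C=C(\I)CO[Si](CC)(CC)CC)C/C(C)=C/[C@@H](C(=C)C(C)C)B1O[C@@H](C2CCCCC2)[C@H](C2CCCCC2)O1
F8 | step 6 | (3R,5E,7S)-7-[(4S,5S)-4,5-dicyclohexyl-1,3,2-dioxaborolan-2-yl]-5,9-dimethyl-8-methylidenedeca-1,5-dien-3-yl (5Z)-7-hydroxy-6-iodo-2-methylidenehept-5-enoate | C=C[C@H](OC(=O)C(=C)CC/C=C(\I)CO)C/C(C)=C/[C@@H](C(=C)C(C)C)B1O[C@@H](C2CCCCC2)[C@H](C2CCCCC2)O1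
F9 | step 15 | (5R)-5-{(2E,4S)-4-[(4R,5R)-4,5-dicyclohexyl-1,3,2-dioxaborolan-2-yl]-2,6-dimethyl-5-methylidenehept-2-en-1-yl}-3-[(3Z)-4-iodo-5-(triethylsilyloxy)pent-3-en-1-yl]furan-2(5H)-one | O=C1O[C@H](C/C(C)=C/[C@@H](C(=C)C(C)C)B2O[C@H](C3CCCCC3)[C@@H](C3CCCCC3)O2)C=C1CC/C=C(\I)CO[Si](CC)(CC)CC
F10 | step 15 | (5R)-5-{(2E,4S)-4-[(4R,5R)-4,5-dicyclohexyl-1,3,2-dioxaborolan-2-yl]-2,6-dimethyl-5-methylidenehept-2-en-1-yl}-3-[(3Z)-5-hydroxy-4-iodopent-3-en-1-yl]furan-2(5H)-one | O=C1O[C@H](C/C(C)=C/[C@@H](C(=C)C(C)C)B2O[C@H](C3CCCCC3)[C@@H](C3CCCCC3)O2)C=C1CC/C=C(\I)CO
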